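## The problem

Planaic acid (15) is a para-depside: two benzene rings, each with a pentyl chain, joined only through one aryl ester. There is no ring to close and no stereocentre, so the task is one of constitution and chemoselectivity. Ring A is a 2,4-dimethoxy-6-pentylbenzoyl group whose acyl carbon sits between the C2 methoxy group and the C6 pentyl chain, and acyl transfer from such a 2,6-disubstituted benzoic acid is slow. Ring B is a 2-methoxy-6-pentylbenzoic acid whose carboxyl group must stay distinguishable from that of ring A to the end; being equally hindered, it has to be masked by a group that leaves by alkyl–oxygen cleavage. The groups that will not survive rough treatment are the aryl ester (hydroxide, alkoxides, amines, hydrides) and the electron-rich dimethoxyarene of ring A (electrophiles, strong oxidants). A classical acylation would also need a ring B phenol with one free and one methylated oxygen, which means telling two phenols apart. The feature that opens another way is ring B C4: it carries the ester oxygen, it is para to the carboxyl carbon, and it is the only ring B carbon whose two neighbours (C3 and C5) both bear hydrogen. A sterically governed C–H functionalisation will find C4 without a directing group, and the O–C4 bond can then be made by passing the ring B aryl group to the carboxylate oxygen of ring A, an atom outside the steric shield of the acyl carbon.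

## Retrosynthesis

15 to 14. The first cut is the alkyl–oxygen bond of a tert-butyl ester on the ring B carboxyl group, giving tert-butyl planaate 14. A tert-butyl group is chosen over benzyl or methyl for three reasons. It leaves as a cation, so the hindered acyl carbon is never attacked and the aryl ester is not exposed to a nucleophile. It has no arene C–H that would compete in the borylation of step 6. It does not invite acyl attack by the amide base of step 5. The forward reaction only has to keep the tert-butyl cation away from ring A.

14 to 5 and 13. The bond cut is O–C4 of ring B, between the ester oxygen and the aryl carbon, not the neighbouring acyl C–O bond. The neighbouring cut would need a ring B phenol and an activated form of acid 5, whose acyl carbon is shielded on both sides. In the chosen cut the nucleophile is the carboxylate oxygen of 2,4-dimethoxy-6-pentylbenzoic acid 5 and the aryl donor is boronic acid 13, with boron on the unhindered C4. The precursors are two monocyclic benzoic acid derivatives of similar size, so the route is convergent, and ring B never passes through a phenol. The forward reaction, a copper-mediated oxidative C–O coupling, must outrun protodeboronation, C–B hydroxylation and biaryl formation.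

13 to 12 to 10. The C–B bond is traced back to a C–H bond. Pinacol boronate 12 is the primary product of an iridium-catalysed C–H borylation of tert-butyl 2-methoxy-6-pentylbenzoate 10, and it is unmasked to 13 because free boronic acids are the proven partners in the coupling. An electrophilic halogenation of 10 would go para to the methoxy group, to C5, so the sterically governed borylation is the only direct way to C4. The forward step needs one accessible C–H bond on ring B and none elsewhere, and 10 meets both conditions.

10 to 7 and 8, 7 to 6. The pentyl chain is cut between its first and second carbon. The benzylic carbon is already present as the methyl group of commercial 2-methoxy-6-methylbenzoic acid 6, and the other four carbons come from 1-bromobutane 8. The ester is installed first (7), so that lateral lithiation gives an ester-stabilised benzylic anion and the product can be purified as a neutral compound. A cross-coupling route would need a halogenated ring B and more steps.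

5 to 4 to 2 to 1. The ring-to-carboxyl bond of acid 5 is cut at the aldehyde oxidation level. Aldehyde 4 comes from formylation of olivetol dimethyl ether 2, which is made by double O-methylation of olivetol 1. Direct lithiation of 2 would go between the two methoxy groups and give the wrong acid. Electrophilic formylation goes next to the pentyl chain, as the target requires.

## Roads not taken

Alternative 1: The cut is made inside acid 5 only: the C6–pentyl and C1–carboxyl bonds of ring A are formed in one flask on an aryne. 1-Fluoro-3,5-dimethoxybenzene A1 is lithiated by pentyllithium A2 between fluorine and a methoxy group. Loss of lithium fluoride gives 3,5-dimethoxybenzyne A3. A second equivalent of A2 adds at the aryne carbon remote from the neighbouring methoxy group, and carboxylation of the resulting aryllithium gives 2,4-dimethoxy-6-pentylbenzoic acid A4, which is identical with 5.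
- Merit: one operation in place of steps 1 to 3, with regiochemistry set by the inductive effect of the flanking methoxy group. In step count for the ring A fragment this road is better.
- Weak points: at least two equivalents of A2 are needed, and A2 has to be prepared. A1 can also be lithiated between its two methoxy groups, where no fluoride can leave, and that anion is carboxylated to a wrong acid. The aryllithium can add to a second molecule of A3.
- Comparison: this road makes a fragment and says nothing about the depside bond. It could replace steps 1 to 3 but does not compete with the key step. The chosen plan sets against it three steps with close precedent in the orcinol series and no excess organolithium. The ring A branch is not on the longest linear sequence, so the saving would not shorten it.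

Alternative 2: The cut removes the depside C–O bond and ring A together. Heating the diketo-dioxinone A5, 6-(2,4-dioxononyl)-2,2-dimethyl-4H-1,3-dioxin-4-one, with the ring B phenol A6, benzyl 4-hydroxy-2-methoxy-6-pentylbenzoate, opens the dioxinone to an acylketene. The phenol oxygen captures it, and the resulting aryl triketo ester folds by a C2-to-C7 aldol condensation and dehydration to the resorcylate depside A7, benzyl 4-(2,4-dihydroxy-6-pentylbenzoyloxy)-2-methoxy-6-pentylbenzoate.
- Merit: the ester forms under neutral thermal conditions before ring A exists, so the hindered acyl carbon is never a problem, and ketene capture by phenols is dependable. In certainty of the ester-forming event this road is at least as good as the chosen one.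
- Weak points: A5 takes several steps and is sensitive. A6 needs the chelated ortho hydroxyl methylated while the more reactive para hydroxyl stays free, which costs protecting-group steps. A7 still needs both ring A hydroxyls methylated, one of them hydrogen-bonded to the ester carbonyl, in the presence of the aryl ester, and then hydrogenolysis.
- Comparison: two steps follow the key step instead of one, and the precursors are longer. The chosen plan sets against it that no phenol on ring B is ever made or differentiated and that all methyl ethers are in place from the start.

Alternative 3: Ring A is made from a pyrone that already carries the depside ester. The pyrone A8, benzyl 2-methoxy-4-[(4-methoxy-2-oxo-6-pentyl-2H-pyran-5-carbonyl)oxy]-6-pentylbenzoate, reacts with 1,1-dimethoxyethene A9 in an inverse-demand [4+2] cycloaddition that forms ring A bonds C5–C6 and C3–C4. Decarboxylation of the bridged adduct and loss of one methoxy group as the alcohol give benzyl planaate A10.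
- Merit: both ring A methoxy groups arrive with the building blocks, no late methylation is needed, and no oxidising metal is used.
- Weak points: the 4-methoxy group is a donor on a diene that should be electron-poor, so the cycloaddition will need heat. A9 is a nucleophile and is then exposed to an aryl ester. The pyrone acid behind A8 is as hindered at its acyl carbon as 5, so the esterification problem is moved, not solved. The ring B phenol is needed again.
- Comparison: more steps and a less certain key step on this substitution pattern. Its one advantage is the absence of an oxidative coupling, and the chosen plan answers that with a known reaction type and a one-step endgame.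

Key step: step 8

Remark: planaic acid has no stereocentre, so no SMILES string carries a stereodescriptor. In step 8 acid 5 is the limiting component and boronic acid 13 is used in about twofold excess.

## Route

Step 1
Reactants: 1 olivetol (5-pentylbenzene-1,3-diol)
Product: 2 1,3-dimethoxy-5-pentylbenzene
Conditions: MeI, K2CO3, acetone, reflux
Reagents that add atoms: iodomethane, CI
Why: Williamson ether synthesis on both phenols; with carbonate in acetone the phenoxide should react at oxygen, and the symmetric diether cannot give isomers.

Step 2
Reactants: 2 1,3-dimethoxy-5-pentylbenzene
Product: 4 2,4-dimethoxy-6-pentylbenzaldehyde, via iminium salt 3 (not isolated)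
Conditions: POCl3, DMF, 0 °C to 70 °C; then ice-water
Reagents that add atoms: N,N-dimethylformamide, CN(C)C=O (formyl carbon, and the dimethylamino group of 3); water, O (carbonyl oxygen); phosphoryl chloride, O=P(Cl)(Cl)Cl (counter-ion of 3 only)
Why: Vilsmeier–Haack formylation; the chloroiminium ion should attack the ring carbon next to the pentyl chain, which is ortho to one methoxy group and para to the other, in preference to the more crowded carbon between the two methoxy groups, as in the orcinol dimethyl ether series. Hydrolysis of iminium salt 3 releases the aldehyde.

Step 3
Reactants: 4 2,4-dimethoxy-6-pentylbenzaldehyde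
Product: 5 2,4-dimethoxy-6-pentylbenzoic acid
Conditions: NaClO2, NaH2PO4, 2-methyl-2-butene, t-BuOH/H2O, rt
Reagents that add atoms: sodium chlorite, [Na+].[O-]Cl=O
Why: Pinnick oxidation; chlorous acid adds to the aldehyde and fragments to the acid, and the alkene traps the hypochlorous acid so that the electron-rich ring is not chlorinated.

Step 4
Reactants: 6 2-methoxy-6-methylbenzoic acid
Product: 7 tert-butyl 2-methoxy-6-methylbenzoate
Conditions: tert-butyl 2,2,2-trichloroacetimidate, BF3·OEt2 (cat.), CH2Cl2/cyclohexane, rt
Reagents that add atoms: tert-butyl 2,2,2-trichloroacetimidate, CC(C)(C)OC(=N)C(Cl)(Cl)Cl
Why: Acid-catalysed O-tert-butylation with a trichloroacetimidate; the carboxyl oxygen is alkylated, so the hindered acyl carbon takes no part and the two ortho substituents do not slow the reaction.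

Step 5
Reactants: 7 tert-butyl 2-methoxy-6-methylbenzoate; 8 1-bromobutane
Product: 10 tert-butyl 2-methoxy-6-pentylbenzoate, via benzylic lithium species 9 (not isolated)
Conditions: LiN(iPr)2, THF, −78 °C; then 8, DMPU, −78 °C to 0 °C
Reagents that add atoms: lithium diisopropylamide, [Li]N(C(C)C)C(C)C (lithium of 9 only)
Why: Lateral lithiation of an ortho-toluate followed by SN2 alkylation; the amide base removes a proton from the methyl group ortho to the ester to give the ester-stabilised benzylic anion 9, which displaces bromide from 8. The tert-butyl ester resists attack by 9, so self-condensation should be suppressed.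

Step 6
Reactants: 10 tert-butyl 2-methoxy-6-pentylbenzoate; 11 bis(pinacolato)diboron
Product: 12 tert-butyl 2-methoxy-6-pentyl-4-(4,4,5,5-tetramethyl-1,3,2-dioxaborolan-2-yl)benzoate
Conditions: [Ir(OMe)(cod)]2 (1.5 mol %), 4,4'-di-tert-butyl-2,2'-bipyridine (3 mol %), MTBE, 60 °C
Reagents that add atoms: none
Why: Iridium-catalysed aromatic C–H borylation, whose site is governed by sterics; C3–H is next to the methoxy group and C5–H next to the pentyl chain, so only C4–H, with hydrogen on both neighbours, should react. The tert-butyl ester offers no competing arene C–H bond.

Step 7
Reactants: 12 tert-butyl 2-methoxy-6-pentyl-4-(4,4,5,5-tetramethyl-1,3,2-dioxaborolan-2-yl)benzoate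
Product: 13 [4-(tert-butoxycarbonyl)-3-methoxy-5-pentylphenyl]boronic acid
Conditions: NaIO4, NH4OAc, acetone/H2O, rt
Reagents that add atoms: water, O
Why: Oxidative cleavage of a pinacol boronate; periodate cleaves the pinacol that is released in the hydrolysis equilibrium to acetone and so drives the equilibrium to the free boronic acid. The buffered, nearly neutral medium should spare the tert-butyl ester.

Step 8
Reactants: 5 2,4-dimethoxy-6-pentylbenzoic acid; 13 [4-(tert-butoxycarbonyl)-3-methoxy-5-pentylphenyl]boronic acid
Product: 14 tert-butyl planaate (tert-butyl 4-[(2,4-dimethoxy-6-pentylbenzoyl)oxy]-2-methoxy-6-pentylbenzoate)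
Conditions: Cu(OTf)2 (0.4 equiv), urea (1 equiv), 4 Å molecular sieves, EtOAc, 60 °C, dry air
Reagents that add atoms: none
Why: Chan–Lam-type oxidative esterification, the known coupling of arylboronic acids with carboxylic acids under Cu(OTf)2 and air. The carboxylate of 5 binds divalent copper, the aryl group of 13 passes from boron to copper, and oxidation of the aryl copper carboxylate by a second divalent copper centre gives a trivalent copper aryl carboxylate. Reductive elimination from this species forms the O–C4 bond of ring B, and the monovalent copper left behind is returned to the divalent state by oxygen. No ring is closed and no stereocentre is formed. The bond-forming atom of 5 is the carboxylate oxygen, which lies outside the pocket made by the C2 methoxy and C6 pentyl groups, so the hindrance that slows acyl transfer does not apply, and the site on ring B is fixed by where step 6 put the boron. The selectivity needed is chemoselectivity for C–O coupling over protodeboronation, C–B hydroxylation and biaryl homocoupling; it is sought by excluding water with molecular sieves, by keeping carboxylate in excess over copper, by the non-nucleophilic triflate counter-ion and by an excess of 13. Urea acts as a neutral ligand and takes up traces of triflic acid, which protects the tert-butyl ester.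

Step 9
Reactants: 14 tert-butyl planaate
Product: 15 planaic acid (4-[(2,4-dimethoxy-6-pentylbenzoyl)oxy]-2-methoxy-6-pentylbenzoic acid)
Conditions: TFA, Et3SiH, CH2Cl2, 0 °C to rt
Reagents that add atoms: none
Why: Acidolysis of a tert-butyl ester by alkyl–oxygen fission; the protonated ester loses the tert-butyl cation, so the hindered acyl carbon is not attacked, and the silane reduces the cation to isobutane before it can alkylate ring A. The aryl ester and the methyl ethers should be inert to trifluoroacetic acid at room temperature.

## Compound list

1 | olivetol (5-pentylbenzene-1,3-diol) | CCCCCc1cc(O)cc(O)c1 | starting material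
2 | 1,3-dimethoxy-5-pentylbenzene | CCCCCc1cc(OC)cc(OC)c1 | intermediate
3 | N-[(2,4-dimethoxy-6-pentylphenyl)methylidene]-N-methylmethanaminium dichlorophosphate (iminium salt) | CCCCCc1cc(OC)cc(OC)c1C=[N+](C)C.[O-]P(=O)(Cl)Cl | intermediate
4 | 2,4-dimethoxy-6-pentylbenzaldehyde | CCCCCc1cc(OC)cc(OC)c1C=O | intermediate
5 | 2,4-dimethoxy-6-pentylbenzoic acid | CCCCCc1cc(OC)cc(OC)c1C(=O)O | intermediate
6 | 2-methoxy-6-methylbenzoic acid | Cc1cccc(OC)c1C(=O)O | starting material
7 | tert-butyl 2-methoxy-6-methylbenzoate | Cc1cccc(OC)c1C(=O)OC(C)(C)C | intermediate
8 | 1-bromobutane | CCCCBr | starting material
9 | tert-butyl 2-(lithiomethyl)-6-methoxybenzoate (benzylic lithium species) | [Li]Cc1cccc(OC)c1C(=O)OC(C)(C)C | intermediate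
10 | tert-butyl 2-methoxy-6-pentylbenzoate | CCCCCc1cccc(OC)c1C(=O)OC(C)(C)C | intermediate
11 | bis(pinacolato)diboron | CC1(C)OB(OC1(C)C)B1OC(C)(C)C(C)(C)O1 | starting material
12 | tert-butyl 2-methoxy-6-pentyl-4-(4,4,5,5-tetramethyl-1,3,2-dioxaborolan-2-yl)benzoate | CCCCCc1cc(B2OC(C)(C)C(C)(C)O2)cc(OC)c1C(=O)OC(C)(C)C | intermediate
13 | [4-(tert-butoxycarbonyl)-3-methoxy-5-pentylphenyl]boronic acid | CCCCCc1cc(B(O)O)cc(OC)c1C(=O)OC(C)(C)C | intermediate
14 | tert-butyl planaate (tert-butyl 4-[(2,4-dimethoxy-6-pentylbenzoyl)oxy]-2-methoxy-6-pentylbenzoate) | CCCCCc1cc(OC(=O)c2c(CCCCC)cc(OC)cc2OC)cc(OC)c1C(=O)OC(C)(C)C | intermediate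
15 | planaic acid (4-[(2,4-dimethoxy-6-pentylbenzoyl)oxy]-2-methoxy-6-pentylbenzoic acid) | CCCCCc1cc(OC(=O)c2c(CCCCC)cc(OC)cc2OC)cc(OC)c1C(=O)O | target

## Step count and risks

Total step count: 9. Longest linear sequence: 6 steps (6 to 7 to 10 to 12 to 13 to 14 to 15, steps 4 to 9). The ring A branch (steps 1 to 3) joins at step 8.

Least certain steps:

Step 8 (key step).
- What may go wrong: aryl transfer to the hindered copper carboxylate may be slower than protodeboronation, than hydroxylation of the C–B bond by traces of water followed by arylation of the phenol so formed, or than oxidative biaryl coupling. The Lewis acidic copper triflate may also strip the tert-butyl group, which would expose a second carboxyl group that competes for the aryl group.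
- Fallback: it keeps the O–C4 disconnection but changes the aryl donor and the metal. It sets out from pinacol boronate 12. CuBr2 in MeOH/H2O at 80 °C should replace boron by bromine to give tert-butyl 4-bromo-2-methoxy-6-pentylbenzoate F1. F1 and acid 5 would then be joined by nickel/photoredox C–O coupling (NiBr2·glyme, 4,4'-di-tert-butyl-2,2'-bipyridine, Ir(ppy)3, a hindered secondary amine base, DMF, blue light). In that coupling a divalent nickel aryl carboxylate is brought to reductive elimination by energy transfer, under basic conditions that are harmless to the tert-butyl ester. The fallback comes back to the route at 14.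

Step 7.
- What may go wrong: incomplete removal of pinacol, because the hydrolysis equilibrium favours the ester, and protodeboronation or boroxine formation during long aqueous treatment and purification.
- Fallback: transesterification in place of oxidative diol cleavage. It sets out from 12. Diethanolamine in diethyl ether should precipitate the diethanolamine boronate, tert-butyl 4-(1,3,6,2-dioxazaborocan-2-yl)-2-methoxy-6-pentylbenzoate F2, and leave the pinacol in solution. Brief shaking of F2 with 0.1 M HCl and ether releases the boronic acid, and the fallback comes back at 13.

Step 5.
- What may go wrong: condensation of the benzylic anion with unreacted ester, competing deprotonation next to the methoxy group, or slow alkylation by the primary bromide so that the anion is quenched back to 7 on work-up.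
- Fallback: alkylation at the carboxylate stage, where no electrophilic ester is present. It sets out from acid 6. Two equivalents of LiN(iPr)2 in THF (−78 °C to 0 °C) give the dianion, lithium 2-(lithiomethyl)-6-methoxybenzoate F3, which is alkylated by 8 to give 2-methoxy-6-pentylbenzoic acid F4 after acidic work-up. tert-Butylation of F4 with tert-butyl 2,2,2-trichloroacetimidate and catalytic BF3·OEt2 brings the fallback back at 10.

Step 3.
- What may go wrong: chlorination of the electron-rich ring by hypochlorous acid if the alkene scavenger does not trap it fast enough, or incomplete oxidation of the hindered aldehyde.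
- Fallback: the carboxyl carbon is introduced as carbon dioxide in place of a formyl group. It sets out from diether 2. N-Bromosuccinimide in MeCN at 0 °C should brominate next to the pentyl chain (para to a methoxy group) to give 2-bromo-1,5-dimethoxy-3-pentylbenzene F5. Bromine–lithium exchange with n-BuLi in THF at −78 °C gives (2,4-dimethoxy-6-pentylphenyl)lithium F6, which is carboxylated with CO2 and acidified, and the fallback comes back at 5.

## Further compounds

F1 | step 8 | tert-butyl 4-bromo-2-methoxy-6-pentylbenzoate | CCCCCc1cc(Br)cc(OC)c1C(=O)OC(C)(C)C
F2 | step 7 | tert-butyl 4-(1,3,6,2-dioxazaborocan-2-yl)-2-methoxy-6-pentylbenzoate | CCCCCc1cc(B2OCCNCCO2)cc(OC)c1C(=O)OC(C)(C)C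
F3 | step 5 | lithium 2-(lithiomethyl)-6-methoxybenzoate | [Li]Cc1cccc(OC)c1C(=O)[O-].[Li+]
F4 | step 5 | 2-methoxy-6-pentylbenzoic acid | CCCCCc1cccc(OC)c1C(=O)O
F5 | step 3 | 2-bromo-1,5-dimethoxy-3-pentylbenzene | CCCCCc1cc(OC)cc(OC)c1Br
F6 | step 3 | (2,4-dimethoxy-6-pentylphenyl)lithium | [Li]c1c(CCCCC)cc(OC)cc1OC
A1 | alternative 1 | 1-fluoro-3,5-dimethoxybenzene | COc1cc(F)cc(OC)c1
A2 | alternative 1 | pentyllithium | [Li]CCCCC
A3 | alternative 1 | 3,5-dimethoxybenzyne | COC1=CC(OC)=CC#C1
A4 | alternative 1 | 2,4-dimethoxy-6-pentylbenzoic acid | CCCCCc1cc(OC)cc(OC)c1C(=O)O
A5 | alternative 2 | 6-(2,4-dioxononyl)-2,2-dimethyl-4H-1,3-dioxin-4-one | CCCCCC(=O)CC(=O)CC1=CC(=O)OC(C)(C)O1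
A6 | alternative 2 | benzyl 4-hydroxy-2-methoxy-6-pentylbenzoate | CCCCCc1cc(O)cc(OC)c1C(=O)OCc1ccccc1
A7 | alternative 2 | benzyl 4-(2,4-dihydroxy-6-pentylbenzoyloxy)-2-methoxy-6-pentylbenzoate | CCCCCc1cc(OC(=O)c2c(CCCCC)cc(O)cc2O)cc(OC)c1C(=O)OCc1ccccc1
A8 | alternative 3 | benzyl 2-methoxy-4-[(4-methoxy-2-oxo-6-pentyl-2H-pyran-5-carbonyl)oxy]-6-pentylbenzoate | CCCCCC1=C(C(=O)Oc2cc(CCCCC)c(C(=O)OCc3ccccc3)c(OC)c2)C(OC)=CC(=O)O1
A9 | alternative 3 | 1,1-dimethoxyethene | C=C(OC)OC
A10 | alternative 3 | benzyl planaate | CCCCCc1cc(OC(=O)c2c(CCCCC)cc(OC)cc2OC)cc(OC)c1C(=O)OCc1ccccc1
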